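## Structural features

The target is made of two 2-(2-phenylethyl)-4H-chromen-4-one units. Unit A (unprimed locants) bears a hydroxyl group at C7, unit B (primed locants) bears one at C8', and one biaryl bond joins C6 to C5'. Each unit is a benzene ring (ring A, ring B) fused to a 4-pyranone (pyranone A, pyranone B) whose C2 or C2' carries a CH2CH2Ph chain. There is no stereocentre, so no neighbouring stereocentres have to be related, and the C6–C5' axis carries no descriptor. The fragile parts are the two pyranones and the two free phenols. The pyranones are vinylogous esters that hydroxide or amines open at C2 or C2', and their side-chain methylene groups are vinylogously acidic; towards acid the skeleton is robust. The real difficulty is twofold. The biaryl bond lies between O7 on ring A and the peri carbonyl C4' on ring B, so a cross-coupling would have to join two ortho-substituted, electron-rich arenes. In addition, four oxygen atoms (O7, O8a, O8', O8a') must be told apart, two ending as phenols and two inside pyranones. Ring A is a 4-arylresorcinol: O7 and O8a are meta, C8 between them is unsubstituted, and the aryl group on C6 is ortho to O7 and para to O8a. This is the pattern formed when a 2-arylvinylketene combines with an alkoxyethyne: C7 is the ketene carbon, C8 and C8a are the alkyne carbons, and C4a, C5 and C6 are the chain of an unsaturated diazo ketone whose C6 is already bonded to ring B.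

## Logic of the disconnections

25 ⇒ 23. The bond O1–C2 of pyranone A and the O–CH3 bonds at O7 and O8' are cut. A 2-hydroxyaryl 1,3-diketone closes to a pyranone under acid, and the same hot acid removes the last two methyl ethers, so one operation ends the synthesis. The gain is an open-chain precursor with pyranone B already in place. The forward step demands tolerance of refluxing HBr, which holds because no acid-labile group remains.

23 ⇒ 20 + 21. The bond C2–C3 is cut. The acyl group is first placed on O8a (22) and then passed to the acetyl carbon C3 through a six-membered transition state, so the C–C bond forms intramolecularly and no external enolate competes. The whole side chain of unit A arrives in 21. The forward step demands that base acts on the acetyl group before it touches the acidic methylene group next to C2' of pyranone B.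

20 ⇒ 18. The bond C4–C4a is cut and the ethyl group returns to O8a. C4a is the only unhindered position that is ortho or para to both ring A oxygens. The Lewis acid that brings in the acetyl group also removes the ethyl ether chelated to it (through 19), so acylation and unmasking of O8a cost one step. The demand is selectivity for ring A over ring B and over the side-chain phenyl rings, and a capped O7.

18 ⇒ 17. The O7–CH3 bond is cut. The methyl ether keeps O7 out of the acylation chemistry and distinguishes O7 from O8a. It costs one step and is removed at the end without a step of its own.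

17 ⇒ 15. The bond O1'–C2' is cut and a methyl group returns to O8a'. The methyl ether at O8a' lies between the acyl group and O8', the position a boron Lewis acid cleaves first, and the freed phenol (16) closes onto C2'. Pyranone B becomes an open 1,3-diketone. The forward step demands that cleavage stops at O8a' and that the free O7 hydroxyl does not capture C4'.

15 ⇒ 13 + 14. The bond C3'–C4' is cut. The lactone carbonyl C4' is an aryl ester and so a good acyl donor, and the methyl carbon of 14 is its nucleophilic partner; the complete side chain of unit B is attached in one step. The demand is a regiodefined kinetic enolate of 14 in excess, because the product consumes a second equivalent of base.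

13 ⇒ 12. The lactone bond O7–C4' is cut. Closing it in the forward direction masks O7 and turns a methyl ester shielded by two ortho substituents into a reactive, ring-constrained aryl ester. Only methanol is lost.

12 ⇒ 6 + 7. Four bonds of ring A are cut: C6–C7, C7–C8, C8a–C4a and C4a–C5. Ring A disappears; what remains of the biaryl bond is the bond from ring B to a side-chain carbon present from the start, so no arene–arene coupling is needed, and ring B keeps C4' as its ester. The forward step (through 8, 9, 10 and 11) demands a clean photochemical Wolff rearrangement and one orientation of the ketene–alkyne union. The substituents of 6 and 7 are kept as they are, because each is removed later without a step of its own: the ester methyl in step 5, the O8a' methyl in step 7, the ethyl in step 9 and the O8' methyl in step 11.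

6 ⇒ 4. The C4a=N2 bond is cut. A methyl ketone is not acidic enough for direct diazo transfer, so it is activated as the trifluoroacetyl derivative 5, and the activating group is lost in the transfer.

4 ⇒ 2 + 3. The double bond C5=C6 is cut. A stabilised ylide gives the E enone from the aldehyde; C6 is the former formyl carbon.

2 ⇒ 1. The ester O–CH3 bond is cut. The forward step must alkylate the carboxylate, because acid-catalysed esterification of the ring-chain tautomeric 1 would give the cyclic pseudo-ester.

## Other disconnections considered

Alternative 1: The cut removes the biaryl bond C6–C5' and the aryl–acyl bond C4a'–C4' together, treating ring B as a 1,2-difunctionalised aryne.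
- Forward step: 4-fluoro-1,2-dimethoxybenzene A1 would be lithiated between fluorine and methoxy and lose LiF on warming. The aryl Grignard reagent (2,4-dimethoxyphenyl)magnesium bromide A2 would add to the aryne at C5', the carbon remote from the methoxy group. The arylmagnesium left at C4a' would be acylated by N-methoxy-N-methyl-5-phenylpent-2-ynamide A3 to give ynone A4. No ring closes.
- In its favour: three simple components, two strategic bonds in one flask, no diazo compound and no photochemistry. A4 is one demethylative 6-endo closure away from pyranone B.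
- Against it here: the aryne must form in the presence of A2 without being consumed by its own lithiated precursor. The organometallic at C4a', flanked by a methoxy group and the new aryl ring, must attack A3 at the carbonyl carbon and not add to the triple bond.
- Comparison: on structure the two plans are equal in avoiding a metal-catalysed coupling of two hindered arenes; the alternative makes the biaryl bond by addition to an aryne, the chosen plan never makes it. Ring A arrives as an undifferentiated dimethyl ether, but acetylation with ortho-dealkylation would differentiate O7 and O8a as in the chosen plan, so this point is equal. On mechanism, regiocontrol rests on the inductive effect of one methoxy group there and on ynol ether polarity here, both well founded; the weaker link of the alternative is acylation of the hindered organometallic. On step economy the alternative is better, by roughly four steps.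

Alternative 2: The cut removes benzene ring B itself (bonds C7'–C8' and C5'–C4a') together with the lactone bond O7–C4'.
- Forward step: 2-(2-phenylethyl)-4H,6H-pyrano[3,2-g]chromene-4,6-dione A5 would be activated by Me3SiOTf as a silyloxybenzopyrylium ion. The methoxy-bearing terminus of 1,4-dimethoxy-1,3-bis(trimethylsilyloxy)buta-1,3-diene A6 would add at C2 of the unsubstituted pyranone. Base would then open that ring by retro-oxa-Michael reaction, the released ketone carbon (future C5') would condense with the active methylene carbon (future C4a') and aromatise, and the ester would lactonise onto O7 to give A7.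
- In its favour: ring B is grown on ring A, so no biaryl coupling is needed, which is equal to the chosen plan. Pyranone A is complete from the start. O8a' emerges as a free phenol distinct from the O8' methyl ether, which is better than the chosen plan, where this distinction depends on selective ether cleavage in step 7.
- Against it here: A5 holds two pyranones and only the unsubstituted one may react. Making A5 requires two identical acetyl groups of a symmetrical resorcinol precursor to be differentiated. After A7 the lactone would have to be opened by the enolate of 14 while a phenoxide sits ortho to the lactone carbonyl and base-sensitive pyranone A is present.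
- Comparison: mechanistically both plans rest on an established benzannulation. The alternative keeps the lactone-opening problem of the chosen plan under harder conditions. Step count should be about equal, so it offers no gain.

Alternative 3: The cut removes only C4–C4a, a late closure of pyranone A at carbon.
- Forward step: phenol A8 (O8a free, O7 methylated, pyranone B in place) would add to ethyl 5-phenylpent-2-ynoate A9 by oxa-Michael reaction. Saponification would give acid A10. Eaton's reagent (P2O5 in CH3SO3H) would convert the acid into an acylium equivalent that attacks C4a to give A11, which is identical with 24.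
- In its favour: pyranone A would form under acid with no strong base near pyranone B, which is better than step 10. No acetylating agent could touch the side-chain phenyl rings. Three operations replace steps 9 and 10 and the ring closure, which is equal in count.
- Against it here: it is an endgame only and solves neither the biaryl bond nor ring B. A8 needs O8a free and O7 capped, the reverse of what the benzannulation delivers in 12, so extra protecting-group operations and a de-ethylation without chelation help would be needed. The E isomer of A10 must isomerise before it can close, and closure at C8 is conceivable, although C4a is less hindered and para to O7.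
- Comparison: it is a possible replacement for the end of the chosen route and not a competing strategy. Mechanistically it is as sound as acetylation followed by acyl transfer. Combined with the benzannulation it would be longer because of the O7/O8a mismatch.

Key step: step 4

Remark: the locants of the two chromone units are used for the corresponding atoms of every intermediate; enolates, phenoxides and boron or aluminium chelates are regarded as ionised or complexed forms of the numbered compounds they derive from; the biaryl axis is regarded as configurationally undefined.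

## Route

Step 1
Reactants: 1 opianic acid (6-formyl-2,3-dimethoxybenzoic acid)
Product: 2 methyl 6-formyl-2,3-dimethoxybenzoate
Conditions: MeI, K2CO3, DMF, 20 °C
Reagents that add atoms: iodomethane, CI
Why: SN2 alkylation of the carboxylate gives the open-chain ester with the aldehyde intact; acid-catalysed esterification is avoided because the lactol tautomer of 1 would lead to the cyclic pseudo-ester.

Step 2
Reactants: 2 methyl 6-formyl-2,3-dimethoxybenzoate; 3 1-(triphenylphosphoranylidene)propan-2-one
Product: 4 methyl 2,3-dimethoxy-6-[(1E)-3-oxobut-1-en-1-yl]benzoate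
Conditions: PhMe, 100 °C
Reagents that add atoms: none
Why: Wittig olefination with a stabilised ylide should give the E enone; the hindered ester does not react with the ylide.

Step 3
Reactants: 4 methyl 2,3-dimethoxy-6-[(1E)-3-oxobut-1-en-1-yl]benzoate
Product: 6 methyl 6-[(1E)-4-diazo-3-oxobut-1-en-1-yl]-2,3-dimethoxybenzoate, via trifluoroacetyl diketone 5 (not isolated)
Conditions: LiN(SiMe3)2, THF, −78 °C; CF3CO2CH2CF3; aq. HCl work-up; then CH3SO2N3, Et3N, H2O, MeCN, 20 °C
Reagents that add atoms: methanesulfonyl azide, CS(=O)(=O)N=[N+]=[N-]
Why: Detrifluoroacetylative diazo transfer: the kinetic enolate at the methyl group (the only enolisable position) is trifluoroacetylated, and the activated methylene of 5 takes up the diazo group with loss of the trifluoroacetyl group as its sulfonamide. The E alkene and the aryl ester are not affected at −78 °C.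

Step 4
Reactants: 6 methyl 6-[(1E)-4-diazo-3-oxobut-1-en-1-yl]-2,3-dimethoxybenzoate; 7 ethoxyethyne
Product: 12 methyl 6-(4-ethoxy-2-hydroxyphenyl)-2,3-dimethoxybenzoate, via vinylketene 8 (not isolated), via cyclobutenone 9 (not isolated), via dienylketene 10 (not isolated), via cyclohexadienone 11 (not isolated)
Conditions: hν (254 nm), 7 (3 equiv), ClCH2CH2Cl, 20 °C; then 80 °C
Reagents that add atoms: none
Why: Irradiation expels N2 from 6 and the photochemical Wolff rearrangement shifts the styryl carbon C5 to the carbene carbon (bond C4a–C5), giving arylvinylketene 8. The electrophilic ketene carbon C7 bonds to the unsubstituted carbon of 7 and the ketene α-carbon C4a to the ethoxy-bearing carbon in a [2+2] cycloaddition (bonds C7–C8 and C8a–C4a), giving 4-alkenylcyclobutenone 9. On heating, 4π-electrocyclic opening of 9 gives dienylketene 10, whose 6π-electrocyclisation closes C6–C7 to dienone 11, and enolisation gives phenol 12. The closest known reaction type is the Danheiser benzannulation in its diazo ketone form with alkoxyalkynes, which gives resorcinol monoethers. Ring A, a six-membered carbocycle, is closed by thermal disrotatory 6π-electrocyclisation of a dienylketene; the four-membered ring of 9 is only a relay. The stereocentres of 9 and 11 are racemic and are erased on aromatisation, so no stereocontrol is required. The selectivity needed is the orientation of the [2+2] step, secured by the polarisation of the ynol ether, which places OEt on C8a (para to the aryl group) and the new hydroxyl on C7 (ortho to it); ring opening of 9 is reversible, so only the rotamer with the alkenyl group turned inward drains to 12. The ester and methoxy groups of ring B are remote from the ketene and act as spectators; any 13 formed by lactonisation in the thermal stage converges in step 5.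

Step 5
Reactants: 12 methyl 6-(4-ethoxy-2-hydroxyphenyl)-2,3-dimethoxybenzoate
Product: 13 3-ethoxy-7,8-dimethoxy-6H-benzo[c]chromen-6-one
Conditions: p-TsOH·H2O (cat.), PhMe, 110 °C, −MeOH
Reagents that add atoms: none
Why: Acid-catalysed intramolecular transesterification (lactonisation) of a 2'-hydroxybiaryl-2-carboxylate, driven by loss of methanol. It masks O7 and converts the shielded methyl ester into an activated aryl ester.

Step 6
Reactants: 13 3-ethoxy-7,8-dimethoxy-6H-benzo[c]chromen-6-one; 14 4-phenylbutan-2-one
Product: 15 1-[6-(4-ethoxy-2-hydroxyphenyl)-2,3-dimethoxyphenyl]-5-phenylpentane-1,3-dione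
Conditions: 14 (2.5 equiv), LiN(i-Pr)2 (2.5 equiv), THF, −78 °C; then 13, −78 → 0 °C; aq. HCl work-up
Reagents that add atoms: none
Why: Crossed Claisen-type C-acylation: the kinetic (methyl) lithium enolate of 14 attacks the lactone carbonyl, and the tetrahedral intermediate collapses with loss of the O7 phenoxide. Deprotonation of the 1,3-diketone by the second equivalent of enolate makes the acylation irreversible and blocks further addition.

Step 7
Reactants: 15 1-[6-(4-ethoxy-2-hydroxyphenyl)-2,3-dimethoxyphenyl]-5-phenylpentane-1,3-dione
Product: 17 5-(4-ethoxy-2-hydroxyphenyl)-8-methoxy-2-(2-phenylethyl)-4H-chromen-4-one, via hydroxy diketone 16 (not isolated)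
Conditions: BCl3, CH2Cl2, −78 → 0 °C; H2O; then conc. HCl, MeOH, 65 °C
Reagents that add atoms: none
Why: BCl3 should cleave only the methyl ether at O8a', which lies beside the acyl group and between two ortho substituents, leaving the unassisted ethers at O8' and O8a. The freed phenol of 16 adds to the aliphatic carbonyl C2' and acid-catalysed dehydration closes pyranone B (cyclodehydration of a 2-hydroxyaryl 1,3-diketone).

Step 8
Reactants: 17 5-(4-ethoxy-2-hydroxyphenyl)-8-methoxy-2-(2-phenylethyl)-4H-chromen-4-one
Product: 18 5-(4-ethoxy-2-methoxyphenyl)-8-methoxy-2-(2-phenylethyl)-4H-chromen-4-one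
Conditions: MeI, K2CO3, acetone, 56 °C
Reagents that add atoms: iodomethane, CI
Why: Williamson O-methylation of the only free phenol; K2CO3 in acetone does not open the pyranone. The ether keeps O7 out of the following acylations and distinguishes it from O8a.

Step 9
Reactants: 18 5-(4-ethoxy-2-methoxyphenyl)-8-methoxy-2-(2-phenylethyl)-4H-chromen-4-one
Product: 20 5-(5-acetyl-4-hydroxy-2-methoxyphenyl)-8-methoxy-2-(2-phenylethyl)-4H-chromen-4-one, via ethoxy ketone 19 (not isolated)
Conditions: AcCl (1.1 equiv), AlCl3 (4 equiv), CH2Cl2, 0 → 40 °C; aq. HCl work-up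
Reagents that add atoms: acetyl chloride, CC(=O)Cl
Why: Friedel–Crafts acetylation at C4a, which is ortho to the ethoxy and para to the methoxy group and the only unhindered doubly activated position; ring B is deactivated by the AlCl3-complexed pyranone and the alkylbenzene rings are far less reactive with one equivalent of acyl chloride. AlCl3 then cleaves the ethyl ether chelated to the new carbonyl group in 19, which unmasks O8a.

Step 10
Reactants: 20 5-(5-acetyl-4-hydroxy-2-methoxyphenyl)-8-methoxy-2-(2-phenylethyl)-4H-chromen-4-one; 21 3-phenylpropanoyl chloride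
Product: 23 1-{2-hydroxy-4-methoxy-5-[8-methoxy-4-oxo-2-(2-phenylethyl)-4H-chromen-5-yl]phenyl}-5-phenylpentane-1,3-dione, via aryl ester 22 (not isolated)
Conditions: LiN(SiMe3)2 (1.05 equiv), THF, −78 °C; 21, −78 → 0 °C; then LiN(SiMe3)2 (2.2 equiv), −78 → 0 °C; aq. HCl work-up
Reagents that add atoms: none
Why: O-Acylation of the lithium phenoxide followed by Baker–Venkataraman rearrangement: the acetyl enolate of 22 takes the acyl group from O8a through a six-membered transition state. The order of addition keeps the acid chloride away from free strong base, and the intramolecular transfer should outrun any reaction at the side-chain methylene of pyranone B.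

Step 11
Reactants: 23 1-{2-hydroxy-4-methoxy-5-[8-methoxy-4-oxo-2-(2-phenylethyl)-4H-chromen-5-yl]phenyl}-5-phenylpentane-1,3-dione
Product: 25 7-hydroxy-6-[8-hydroxy-4-oxo-2-(2-phenylethyl)-4H-chromen-5-yl]-2-(2-phenylethyl)-4H-chromen-4-one, via dimethyl ether 24 (not isolated)
Conditions: 48% aq. HBr, AcOH, 118 °C
Reagents that add atoms: none
Why: Acid-catalysed cyclodehydration of the 2-hydroxyaryl 1,3-diketone closes pyranone A (bond O1–C2) to give 24, and HBr then cleaves the two aryl methyl ethers by bromide attack on the protonated ethers. Pyranones and phenylethyl chains are stable to hot acid.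

## Compound list

1 | opianic acid (6-formyl-2,3-dimethoxybenzoic acid) | COc1ccc(C=O)c(C(=O)O)c1OC | starting material
2 | methyl 6-formyl-2,3-dimethoxybenzoate | COC(=O)c1c(C=O)ccc(OC)c1OC | intermediate
3 | 1-(triphenylphosphoranylidene)propan-2-one | CC(=O)C=P(c1ccccc1)(c1ccccc1)c1ccccc1 | starting material
4 | methyl 2,3-dimethoxy-6-[(1E)-3-oxobut-1-en-1-yl]benzoate | COC(=O)c1c(OC)c(OC)ccc1/C=C/C(C)=O | intermediate
5 | methyl 2,3-dimethoxy-6-[(1E)-6,6,6-trifluoro-3,5-dioxohex-1-en-1-yl]benzoate | COC(=O)c1c(OC)c(OC)ccc1/C=C/C(=O)CC(=O)C(F)(F)F | intermediate (not isolated)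
6 | methyl 6-[(1E)-4-diazo-3-oxobut-1-en-1-yl]-2,3-dimethoxybenzoate | COC(=O)c1c(OC)c(OC)ccc1/C=C/C(=O)C=[N+]=[N-] | intermediate
7 | ethoxyethyne | C#COCC | starting material
8 | methyl 2,3-dimethoxy-6-[(1E)-4-oxobuta-1,3-dien-1-yl]benzoate (arylvinylketene) | COC(=O)c1c(OC)c(OC)ccc1/C=C/C=C=O | intermediate (not isolated)
9 | methyl 6-[(E)-2-(2-ethoxy-4-oxocyclobut-2-en-1-yl)ethenyl]-2,3-dimethoxybenzoate (racemic) | COC(=O)c1c(OC)c(OC)ccc1/C=C/C1C(OCC)=CC1=O | intermediate (not isolated)
10 | methyl 6-[(1E,3E)-4-ethoxy-6-oxohexa-1,3,5-trien-1-yl]-2,3-dimethoxybenzoate (dienylketene) | COC(=O)c1c(OC)c(OC)ccc1/C=C/C=C(/OCC)C=C=O | intermediate (not isolated)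
11 | methyl 6-(4-ethoxy-2-oxocyclohexa-3,5-dien-1-yl)-2,3-dimethoxybenzoate (racemic) | COC(=O)c1c(OC)c(OC)ccc1C1C=CC(OCC)=CC1=O | intermediate (not isolated)
12 | methyl 6-(4-ethoxy-2-hydroxyphenyl)-2,3-dimethoxybenzoate | COC(=O)c1c(OC)c(OC)ccc1-c1ccc(OCC)cc1O | intermediate
13 | 3-ethoxy-7,8-dimethoxy-6H-benzo[c]chromen-6-one | CCOc1ccc2c(c1)oc(=O)c1c(OC)c(OC)ccc21 | intermediate
14 | 4-phenylbutan-2-one | CC(=O)CCc1ccccc1 | starting material
15 | 1-[6-(4-ethoxy-2-hydroxyphenyl)-2,3-dimethoxyphenyl]-5-phenylpentane-1,3-dione | CCOc1ccc(c(O)c1)-c1ccc(OC)c(OC)c1C(=O)CC(=O)CCc1ccccc1 | intermediate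
16 | 1-[6-(4-ethoxy-2-hydroxyphenyl)-2-hydroxy-3-methoxyphenyl]-5-phenylpentane-1,3-dione | CCOc1ccc(c(O)c1)-c1ccc(OC)c(O)c1C(=O)CC(=O)CCc1ccccc1 | intermediate (not isolated)
17 | 5-(4-ethoxy-2-hydroxyphenyl)-8-methoxy-2-(2-phenylethyl)-4H-chromen-4-one | CCOc1ccc(c(O)c1)-c1ccc(OC)c2oc(CCc3ccccc3)cc(=O)c12 | intermediate
18 | 5-(4-ethoxy-2-methoxyphenyl)-8-methoxy-2-(2-phenylethyl)-4H-chromen-4-one | CCOc1ccc(c(OC)c1)-c1ccc(OC)c2oc(CCc3ccccc3)cc(=O)c12 | intermediate
19 | 5-(5-acetyl-4-ethoxy-2-methoxyphenyl)-8-methoxy-2-(2-phenylethyl)-4H-chromen-4-one | CCOc1cc(OC)c(cc1C(C)=O)-c1ccc(OC)c2oc(CCc3ccccc3)cc(=O)c12 | intermediate (not isolated)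
20 | 5-(5-acetyl-4-hydroxy-2-methoxyphenyl)-8-methoxy-2-(2-phenylethyl)-4H-chromen-4-one | CC(=O)c1cc(c(OC)cc1O)-c1ccc(OC)c2oc(CCc3ccccc3)cc(=O)c12 | intermediate
21 | 3-phenylpropanoyl chloride | O=C(Cl)CCc1ccccc1 | starting material
22 | 2-acetyl-5-methoxy-4-[8-methoxy-4-oxo-2-(2-phenylethyl)-4H-chromen-5-yl]phenyl 3-phenylpropanoate | O=C(CCc1ccccc1)Oc1cc(OC)c(cc1C(C)=O)-c1ccc(OC)c2oc(CCc3ccccc3)cc(=O)c12 | intermediate (not isolated)
23 | 1-{2-hydroxy-4-methoxy-5-[8-methoxy-4-oxo-2-(2-phenylethyl)-4H-chromen-5-yl]phenyl}-5-phenylpentane-1,3-dione | O=C(CC(=O)CCc1ccccc1)c1cc(c(OC)cc1O)-c1ccc(OC)c2oc(CCc3ccccc3)cc(=O)c12 | intermediate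
24 | 7-methoxy-6-[8-methoxy-4-oxo-2-(2-phenylethyl)-4H-chromen-5-yl]-2-(2-phenylethyl)-4H-chromen-4-one | COc1cc2oc(CCc3ccccc3)cc(=O)c2cc1-c1ccc(OC)c2oc(CCc3ccccc3)cc(=O)c12 | intermediate (not isolated)
25 | 7-hydroxy-6-[8-hydroxy-4-oxo-2-(2-phenylethyl)-4H-chromen-5-yl]-2-(2-phenylethyl)-4H-chromen-4-one | O=c1cc(CCc2ccccc2)oc2cc(O)c(-c3ccc(O)c4oc(CCc5ccccc5)cc(=O)c34)cc12 | target

## Step count and least certain steps

Total step count: 11 steps. Longest linear sequence: 11 steps (1 to 25); 3, 7, 14 and 21 enter as purchased building blocks.

Step 4 (key step).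
- What may go wrong: photochemical E/Z isomerisation of the styryl unit and secondary photoreactions of 6 or of the phenolic product compete with the Wolff rearrangement. The vinylketene may be lost by dimerisation or by capture through the phenol already formed before it meets the alkyne. Incomplete thermal opening of the cyclobutenone would lower throughput further.
- Fallback: the ring construction is given up and the two arenes are joined. Setting out from 2, Baeyer–Villiger oxidation with mCPBA (CH2Cl2) would give the aryl formate methyl 6-(formyloxy)-2,3-dimethoxybenzoate F1. Methanolysis (K2CO3, MeOH) would give methyl 6-hydroxy-2,3-dimethoxybenzoate F2, and Tf2O with pyridine would give methyl 2,3-dimethoxy-6-{[(trifluoromethyl)sulfonyl]oxy}benzoate F3. Suzuki–Miyaura coupling of F3 with (4-ethoxy-2-hydroxyphenyl)boronic acid F4 (Pd(OAc)2, SPhos, K3PO4, PhMe–H2O, 90 °C) would give 12, which should lactonise under these conditions or on acidic work-up. The route is rejoined at 13.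

Step 6.
- What may go wrong: attack of the enolate on the lactone carbonyl is slowed by the neighbouring methoxy group, so proton transfer, self-aldol condensation of the ketone and acylation through the internal enolate may take over.
- Fallback: the acyl carbon is made the partner of an acetylide instead. Setting out from 13, aminolysis with MeNH(OMe)·HCl and AlMe3 would give 6-(4-ethoxy-2-hydroxyphenyl)-N,2,3-trimethoxy-N-methylbenzamide F5. Methylation (MeI, K2CO3) would give 6-(4-ethoxy-2-methoxyphenyl)-N,2,3-trimethoxy-N-methylbenzamide F6. The lithium acetylide of but-3-yn-1-ylbenzene F7 (n-BuLi, THF, −78 °C) would convert F6 into 1-[6-(4-ethoxy-2-methoxyphenyl)-2,3-dimethoxyphenyl]-5-phenylpent-2-yn-1-one F8. BCl3 would cleave the methyl ether beside the carbonyl group to give 1-[6-(4-ethoxy-2-methoxyphenyl)-2-hydroxy-3-methoxyphenyl]-5-phenylpent-2-yn-1-one F9, and Et2NH in EtOH would close it by 6-endo oxa-Michael addition. The route is rejoined at 18, which also bypasses steps 7 and 8.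

Step 7.
- What may go wrong: ether cleavage may not stay confined to O8a' once boron is bound in the diketonate chelate. The C7 hydroxyl may add reversibly to C4' (six-membered hemiketal, then dehydration to an alkylidene benzo[c]chromene) and divert material from pyranone closure.
- Fallback: no selectivity is asked for. Setting out from 15, BBr3 (CH2Cl2, −78 → 20 °C) would remove all three alkyl groups, and hot aqueous HCl in dioxane would close the ring under thermodynamic control, where adducts at C4' revert and only the pyranone is formed irreversibly. This would give 5-(2,4-dihydroxyphenyl)-8-hydroxy-2-(2-phenylethyl)-4H-chromen-4-one F10. Permethylation (MeI, K2CO3, DMF) would give 5-(2,4-dimethoxyphenyl)-8-methoxy-2-(2-phenylethyl)-4H-chromen-4-one F11. Friedel–Crafts acetylation (AcCl, AlCl3) would give 5-(5-acetyl-2,4-dimethoxyphenyl)-8-methoxy-2-(2-phenylethyl)-4H-chromen-4-one F12, whose methyl ether ortho to the acetyl group is cleaved by the same AlCl3. The route is rejoined at 20.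

Step 9.
- What may go wrong: acylation may spread to the side-chain phenyl rings if acyl chloride is in excess, de-ethylation may stay incomplete, or further methyl ethers may be lost on prolonged exposure to AlCl3.
- Fallback: halogenation and cross-coupling replace electrophilic acylation. Setting out from 18, NBS in MeCN at 0 °C would brominate the most activated position to give 5-(5-bromo-4-ethoxy-2-methoxyphenyl)-8-methoxy-2-(2-phenylethyl)-4H-chromen-4-one F13. Stille coupling with tributyl(1-ethoxyethenyl)stannane F14 (Pd(PPh3)4, PhMe, 100 °C) would give 5-[4-ethoxy-5-(1-ethoxyethenyl)-2-methoxyphenyl]-8-methoxy-2-(2-phenylethyl)-4H-chromen-4-one F15. Aqueous HCl would hydrolyse the enol ether to 19, and BCl3 would then remove the ethyl group chelated to the ketone. The route is rejoined at 20.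

Step 10.
- What may go wrong: the base may deprotonate the side-chain methylene next to C2' of pyranone B, leading to intermolecular acyl transfer to that position. Elimination of a ketene from the ester would return 20.
- Fallback: strong base is avoided. Setting out from 20, condensation with 3-phenylpropanal F16 under pyrrolidine catalysis (EtOH, 60 °C; Kabbe-type aldol condensation and oxa-Michael closure) would give racemic 7-methoxy-6-[8-methoxy-4-oxo-2-(2-phenylethyl)-4H-chromen-5-yl]-2-(2-phenylethyl)-2,3-dihydro-4H-chromen-4-one F17. Dehydrogenation with IBX (DMSO, 80 °C) would introduce the C2=C3 double bond. The route is rejoined at 24, from which the ether cleavage of step 11 leads to 25.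

## Further compounds

F1 | step 4 | methyl 6-(formyloxy)-2,3-dimethoxybenzoate | COC(=O)c1c(OC=O)ccc(OC)c1OC
F2 | step 4 | methyl 6-hydroxy-2,3-dimethoxybenzoate | COC(=O)c1c(O)ccc(OC)c1OC
F3 | step 4 | methyl 2,3-dimethoxy-6-{[(trifluoromethyl)sulfonyl]oxy}benzoate | COC(=O)c1c(OS(=O)(=O)C(F)(F)F)ccc(OC)c1OC
F4 | step 4 | (4-ethoxy-2-hydroxyphenyl)boronic acid | CCOc1ccc(B(O)O)c(O)c1
F5 | step 6 | 6-(4-ethoxy-2-hydroxyphenyl)-N,2,3-trimethoxy-N-methylbenzamide | CCOc1ccc(c(O)c1)-c1ccc(OC)c(OC)c1C(=O)N(C)OC
F6 | step 6 | 6-(4-ethoxy-2-methoxyphenyl)-N,2,3-trimethoxy-N-methylbenzamide | CCOc1ccc(c(OC)c1)-c1ccc(OC)c(OC)c1C(=O)N(C)OC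
F7 | step 6 | but-3-yn-1-ylbenzene | C#CCCc1ccccc1
F8 | step 6 | 1-[6-(4-ethoxy-2-methoxyphenyl)-2,3-dimethoxyphenyl]-5-phenylpent-2-yn-1-one | CCOc1ccc(c(OC)c1)-c1ccc(OC)c(OC)c1C(=O)C#CCCc1ccccc1
F9 | step 6 | 1-[6-(4-ethoxy-2-methoxyphenyl)-2-hydroxy-3-methoxyphenyl]-5-phenylpent-2-yn-1-one | CCOc1ccc(c(OC)c1)-c1ccc(OC)c(O)c1C(=O)C#CCCc1ccccc1
F10 | step 7 | 5-(2,4-dihydroxyphenyl)-8-hydroxy-2-(2-phenylethyl)-4H-chromen-4-one | Oc1ccc(c(O)c1)-c1ccc(O)c2oc(CCc3ccccc3)cc(=O)c12
F11 | step 7 | 5-(2,4-dimethoxyphenyl)-8-methoxy-2-(2-phenylethyl)-4H-chromen-4-one | COc1ccc(c(OC)c1)-c1ccc(OC)c2oc(CCc3ccccc3)cc(=O)c12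
F12 | step 7 | 5-(5-acetyl-2,4-dimethoxyphenyl)-8-methoxy-2-(2-phenylethyl)-4H-chromen-4-one | COc1cc(OC)c(cc1C(C)=O)-c1ccc(OC)c2oc(CCc3ccccc3)cc(=O)c12
F13 | step 9 | 5-(5-bromo-4-ethoxy-2-methoxyphenyl)-8-methoxy-2-(2-phenylethyl)-4H-chromen-4-one | CCOc1cc(OC)c(cc1Br)-c1ccc(OC)c2oc(CCc3ccccc3)cc(=O)c12
F14 | step 9 | tributyl(1-ethoxyethenyl)stannane | CCCC[Sn](CCCC)(CCCC)C(=C)OCC
F15 | step 9 | 5-[4-ethoxy-5-(1-ethoxyethenyl)-2-methoxyphenyl]-8-methoxy-2-(2-phenylethyl)-4H-chromen-4-one | CCOC(=C)c1cc(c(OC)cc1OCC)-c1ccc(OC)c2oc(CCc3ccccc3)cc(=O)c12
F16 | step 10 | 3-phenylpropanal | O=CCCc1ccccc1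
F17 | step 10 | 7-methoxy-6-[8-methoxy-4-oxo-2-(2-phenylethyl)-4H-chromen-5-yl]-2-(2-phenylethyl)-2,3-dihydro-4H-chromen-4-one (racemic) | COc1cc2OC(CCc3ccccc3)CC(=O)c2cc1-c1ccc(OC)c2oc(CCc3ccccc3)cc(=O)c12
A1 | alternative 1 | 4-fluoro-1,2-dimethoxybenzene | COc1ccc(F)cc1OC
A2 | alternative 1 | (2,4-dimethoxyphenyl)magnesium bromide | COc1ccc([Mg]Br)c(OC)c1
A3 | alternative 1 | N-methoxy-N-methyl-5-phenylpent-2-ynamide | CON(C)C(=O)C#CCCc1ccccc1
A4 | alternative 1 | 1-[6-(2,4-dimethoxyphenyl)-2,3-dimethoxyphenyl]-5-phenylpent-2-yn-1-one | COc1ccc(-c2ccc(OC)c(OC)c2C(=O)C#CCCc2ccccc2)c(OC)c1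
A5 | alternative 2 | 2-(2-phenylethyl)-4H,6H-pyrano[3,2-g]chromene-4,6-dione | O=c1cc(CCc2ccccc2)oc2cc3occc(=O)c3cc12
A6 | alternative 2 | 1,4-dimethoxy-1,3-bis(trimethylsilyloxy)buta-1,3-diene (alkene geometry not defined) | COC=C(O[Si](C)(C)C)C=C(OC)O[Si](C)(C)C
A7 | alternative 2 | 2-(2-phenylethyl)chromen-4-one fused across C6–C7 to a 7-hydroxy-8-methoxy-6H-benzo[c]chromen-6-one (lactone from O7 to C4', biaryl bond C6–C5') | O=c1cc(CCc2ccccc2)oc2cc3oc(=O)c4c(O)c(OC)ccc4c3cc12
A8 | alternative 3 | 5-(4-hydroxy-2-methoxyphenyl)-8-methoxy-2-(2-phenylethyl)-4H-chromen-4-one | Oc1ccc(c(OC)c1)-c1ccc(OC)c2oc(CCc3ccccc3)cc(=O)c12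
A9 | alternative 3 | ethyl 5-phenylpent-2-ynoate | CCOC(=O)C#CCCc1ccccc1
A10 | alternative 3 | (2E)-3-{3-methoxy-4-[8-methoxy-4-oxo-2-(2-phenylethyl)-4H-chromen-5-yl]phenoxy}-5-phenylpent-2-enoic acid | OC(=O)/C=C(/Oc1ccc(c(OC)c1)-c1ccc(OC)c2oc(CCc3ccccc3)cc(=O)c12)CCc1ccccc1
A11 | alternative 3 | 7-methoxy-6-[8-methoxy-4-oxo-2-(2-phenylethyl)-4H-chromen-5-yl]-2-(2-phenylethyl)-4H-chromen-4-one (identical with 24) | COc1cc2oc(CCc3ccccc3)cc(=O)c2cc1-c1ccc(OC)c2oc(CCc3ccccc3)cc(=O)c12
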